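**Plan**

1. Retrosynthesis: the central dihydropyran (ring C) is cut at its two C–C bonds, C-3 of quinolone A–CH(CH=CMe2) and the ring-fusion bond CH(CMe2)–CH(O). This is a retro-[4+2] that leaves an O-aryl oxocarbenium ion and a tethered (E)-diene. The cation is traced back to a plain CH2–O ether one oxidation level lower, so no helper group has to be removed afterwards.
2. The ether is cut at CH2–O (Mitsunobu) into a 4-hydroxyquinolone and a 3-hydroxymethylquinolone. The latter goes back through its aldehyde to a 4-chloro-3-formylquinolone and a tertiary dienol (C-4–O bond, addition–elimination). The chloroaldehyde comes from the same 4-hydroxyquinolone, so one quinolone serves both halves.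
3. Forward: quinolone ring from 2,3-dimethoxyaniline (steps 1–2), chloroformylation (3), dienol (4), dienyl ether (5), reduction (6), ether link (7). Step 8 then closes the dimethylpyran (ring D) and ring C in one operation.
4. Enabling feature: in ring C, the atoms C-3=C-4–O of quinolone A and the benzylic O–CH on C-3 of quinolone B are the skeleton of a 2-oxonia-diene. The other two ring carbons are a former (E)-alkene, and the 2-methylprop-1-enyl group marks a dimethylallyl cation that C-3 of quinolone A captures. The O–CMe2 chain of ring D is the tether.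
5. Stereochemistry: all three stereocentres arise in step 8. Absolute configuration comes from a chiral phosphate counter-anion paired with the oxocarbenium ion; relative configuration comes from the (E)-alkene (trans) and the cis closure of the ring fusion.

Key step: step 8

Remark 1: commercial 6-methylhepta-3,5-dien-2-one is taken as its (3E) isomer; any (3Z) content would be removed at the dienol stage.
Remark 2: the sense of induction of the chiral phosphate in step 8 cannot be derived from precedent; the catalyst enantiomer that leads to 17 would be assigned by a test run.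

**Route**

Step 1
Reactants: 1 2,3-dimethoxyaniline
Product: 3 2,3-dimethoxy-N-methylaniline, via N-(methoxymethyl)aniline 2 (not isolated)
Conditions: (CH2O)n, NaOMe, MeOH, 40 °C; then NaBH4, reflux
Reagents that add atoms: formaldehyde (from paraformaldehyde), C=O
Why: Reductive mono-N-methylation, in which the methoxide-mediated condensation with formaldehyde should stop at the N-(methoxymethyl) adduct that NaBH4 then reduces, so that dimethylation is avoided.

Step 2
Reactants: 3 2,3-dimethoxy-N-methylaniline; 4 bis(2,4,6-trichlorophenyl) malonate
Product: 6 4-hydroxy-7,8-dimethoxy-1-methylquinolin-2(1H)-one, via malonamate aryl ester 5 (not isolated)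
Conditions: Ph2O, 220 °C
Reagents that add atoms: none
Why: Thermal malonylation of the secondary aniline by the activated aryl malonate and ring closure of the aryl malonamate (intramolecular Friedel–Crafts-type acylation through the acylketene) should give the 4-hydroxy-2-quinolone, since only one ortho position is free and it lies para to a methoxy group.

Step 3
Reactants: 6 4-hydroxy-7,8-dimethoxy-1-methylquinolin-2(1H)-one
Product: 8 4-chloro-7,8-dimethoxy-1-methyl-2-oxo-1,2-dihydroquinoline-3-carbaldehyde, via iminium chloride 7 (not isolated)
Conditions: POCl3 (3 equiv), DMF, 0 → 70 °C; then ice, aq. NaOAc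
Reagents that add atoms: N,N-dimethylformamide CN(C)C=O (formyl carbon); phosphoryl chloride O=P(Cl)(Cl)Cl (chlorine); water O (aldehyde oxygen)
Why: Vilsmeier–Haack chloroformylation, in which the enol carbon C-3 is formylated and the vinylogous acid OH is exchanged for chloride, as is usual for N-alkyl-4-hydroxy-2-quinolones and 4-hydroxycoumarins.

Step 4
Reactants: 9 (3E)-6-methylhepta-3,5-dien-2-one
Product: 10 (3E)-2,6-dimethylhepta-3,5-dien-2-ol
Conditions: MeLi (1.1 equiv), Et2O, −78 °C; aq. NH4Cl
Reagents that add atoms: methyllithium [Li]C
Why: 1,2-Addition of a hard organolithium to the enone carbonyl at low temperature should leave the diene and its (E) geometry untouched.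

Step 5
Reactants: 10 (3E)-2,6-dimethylhepta-3,5-dien-2-ol; 8 4-chloro-7,8-dimethoxy-1-methyl-2-oxo-1,2-dihydroquinoline-3-carbaldehyde
Product: 12 4-{[(3E)-2,6-dimethylhepta-3,5-dien-2-yl]oxy}-7,8-dimethoxy-1-methyl-2-oxo-1,2-dihydroquinoline-3-carbaldehyde, via sodium alkoxide 11 (not isolated)
Conditions: NaH (1.0 equiv), THF, 0 °C; then 8, −20 → 0 °C
Reagents that add atoms: none
Why: Addition–elimination at C-4 of a vinylogous acid chloride (SNAr type) that is activated by both the lactam carbonyl and the formyl group; addition of the tertiary alkoxide to the aldehyde is reversible, so chloride displacement should prevail.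

Step 6
Reactants: 12 4-{[(3E)-2,6-dimethylhepta-3,5-dien-2-yl]oxy}-7,8-dimethoxy-1-methyl-2-oxo-1,2-dihydroquinoline-3-carbaldehyde
Product: 13 4-{[(3E)-2,6-dimethylhepta-3,5-dien-2-yl]oxy}-3-(hydroxymethyl)-7,8-dimethoxy-1-methylquinolin-2(1H)-one
Conditions: iBu2AlH (1.1 equiv), CH2Cl2, −78 °C; aq. potassium sodium tartrate
Reagents that add atoms: none
Why: Aprotic 1,2-reduction of the aldehyde at −78 °C, where the lactam carbonyl is inert and no free alkoxide or acid is present that could exchange or ionise the tertiary dienyl ether.

Step 7
Reactants: 13 4-{[(3E)-2,6-dimethylhepta-3,5-dien-2-yl]oxy}-3-(hydroxymethyl)-7,8-dimethoxy-1-methylquinolin-2(1H)-one; 6 4-hydroxy-7,8-dimethoxy-1-methylquinolin-2(1H)-one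
Product: 14 3-{[(7,8-dimethoxy-1-methyl-2-oxo-1,2-dihydroquinolin-4-yl)oxy]methyl}-4-{[(3E)-2,6-dimethylhepta-3,5-dien-2-yl]oxy}-7,8-dimethoxy-1-methylquinolin-2(1H)-one
Conditions: PPh3, diisopropyl azodicarboxylate, THF, 0 °C → rt
Reagents that add atoms: none
Why: Mitsunobu etherification under neutral conditions, in which the acidic 4-hydroxyquinolone (pKa about 6) should be alkylated on O-4 by the activated primary alcohol in an SN2 process, the usual outcome for 4-hydroxy-2-quinolones and 4-hydroxycoumarins.

Step 8
Reactants: 14 3-{[(7,8-dimethoxy-1-methyl-2-oxo-1,2-dihydroquinolin-4-yl)oxy]methyl}-4-{[(3E)-2,6-dimethylhepta-3,5-dien-2-yl]oxy}-7,8-dimethoxy-1-methylquinolin-2(1H)-one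
Product: 17 CNP0314650.1 (the target), via oxocarbenium ion 15 (not isolated), via allyl cation 16 (not isolated)
Conditions: DDQ (1.1 equiv), 3,3′-bis(2,4,6-triisopropylphenyl)-1,1′-binaphthyl-2,2′-diyl hydrogen phosphate (10 mol %, of the handedness that gives 17), powdered 4 Å molecular sieves, toluene/CH2Cl2, −40 → 0 °C
Reagents that add atoms: none
Why: Proposed new method: DDQ, hydrogen-bonded to the chiral phosphoric acid, should abstract hydride from the only C–H bond that is both α to oxygen and benzylic to the electron-rich C-3 of quinolone B, so that the O-aryl oxocarbenium ion 15 is born as a contact ion pair with the chiral phosphate while the hydroquinone precipitates; 15 is a 2-oxonia-diene (C-3=C-4–O+=CH) that should add across the tethered (E)-alkene in a stepwise cationic [4+2] process, first by Prins attack of the proximal diene carbon on the cationic carbon and then by Friedel–Crafts capture of the dimethylallyl cation 16 at C-3 of quinolone A with loss of a proton to the phosphate. The closest known reaction types are the oxa-Povarov reaction of aryl oxocarbenium ions with alkenes (intermolecular, Lewis acid, racemic), the intramolecular Povarov reaction of 2-(alkenyloxy)aryl aldimines, DDQ-mediated oxidative Prins cyclisations of benzylic ethers and chiral phosphate counter-anion catalysis; their combination in an enantioselective intramolecular form is not known. Ring D closes in a 6-exo-trig mode (new bond CH(O)–CH(CMe2)) and ring C in a 6-endo-trig mode at the C-3=C-4 enol ether bond of quinolone A (new bond C-3–CH(CH=CMe2)). The O–CH centre is set in the Prins step by the face of the cation that the chiral phosphate leaves open (absolute control); the adjacent ring-fusion centre follows from the cis closure, in which the C–O bond at the benzylic carbon stands pseudo-axial and away from the C-2 carbonyl of quinolone B; the third centre follows from the (E)-alkene geometry, which places the 2-methylprop-1-enyl group trans to the CMe2 carbon and pseudo-axial, away from the C-2 carbonyl of quinolone A. The step needs site selectivity of the oxidation (secured by the single doubly activated CH2 and by the quaternary dienyl ether carbon, which bears no hydrogen), regioselectivity of the Prins attack (only the proximal alkene carbon gives a six-membered ring and the dimethylallyl cation) and closure at the secondary allyl terminus (six-membered instead of eight-membered ring).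

**Compound list**

1 | 2,3-dimethoxyaniline | COc1cccc(N)c1OC | starting material
2 | N-(methoxymethyl)-2,3-dimethoxyaniline | COCNc1cccc(OC)c1OC | intermediate
3 | 2,3-dimethoxy-N-methylaniline | CNc1cccc(OC)c1OC | intermediate
4 | bis(2,4,6-trichlorophenyl) malonate | O=C(CC(=O)Oc1c(Cl)cc(Cl)cc1Cl)Oc1c(Cl)cc(Cl)cc1Cl | starting material
5 | 2,4,6-trichlorophenyl 3-[(2,3-dimethoxyphenyl)(methyl)amino]-3-oxopropanoate | COc1cccc(N(C)C(=O)CC(=O)Oc2c(Cl)cc(Cl)cc2Cl)c1OC | intermediate
6 | 4-hydroxy-7,8-dimethoxy-1-methylquinolin-2(1H)-one | COc1ccc2c(O)cc(=O)n(C)c2c1OC | intermediate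
7 | [(4-chloro-7,8-dimethoxy-1-methyl-2-oxo-1,2-dihydroquinolin-3-yl)methylidene]dimethylammonium chloride | C[N+](C)=Cc1c(Cl)c2ccc(OC)c(OC)c2n(C)c1=O.[Cl-] | intermediate
8 | 4-chloro-7,8-dimethoxy-1-methyl-2-oxo-1,2-dihydroquinoline-3-carbaldehyde | O=Cc1c(Cl)c2ccc(OC)c(OC)c2n(C)c1=O | intermediate
9 | (3E)-6-methylhepta-3,5-dien-2-one | CC(C)=C/C=C/C(C)=O | starting material
10 | (3E)-2,6-dimethylhepta-3,5-dien-2-ol | CC(C)=C/C=C/C(C)(C)O | intermediate
11 | sodium (3E)-2,6-dimethylhepta-3,5-dien-2-olate | CC(C)=C/C=C/C(C)(C)[O-].[Na+] | intermediate
12 | 4-{[(3E)-2,6-dimethylhepta-3,5-dien-2-yl]oxy}-7,8-dimethoxy-1-methyl-2-oxo-1,2-dihydroquinoline-3-carbaldehyde | CC(C)=C/C=C/C(C)(C)Oc1c(C=O)c(=O)n(C)c2c(OC)c(OC)ccc12 | intermediate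
13 | 4-{[(3E)-2,6-dimethylhepta-3,5-dien-2-yl]oxy}-3-(hydroxymethyl)-7,8-dimethoxy-1-methylquinolin-2(1H)-one | CC(C)=C/C=C/C(C)(C)Oc1c(CO)c(=O)n(C)c2c(OC)c(OC)ccc12 | intermediate
14 | 3-{[(7,8-dimethoxy-1-methyl-2-oxo-1,2-dihydroquinolin-4-yl)oxy]methyl}-4-{[(3E)-2,6-dimethylhepta-3,5-dien-2-yl]oxy}-7,8-dimethoxy-1-methylquinolin-2(1H)-one | CC(C)=C/C=C/C(C)(C)Oc1c(COc2cc(=O)n(C)c3c(OC)c(OC)ccc23)c(=O)n(C)c2c(OC)c(OC)ccc12 | intermediate
15 | O-aryl oxocarbenium ion derived from 14 by loss of hydride at the O–CH2 carbon (phosphate counter-ion) | CC(C)=C/C=C/C(C)(C)Oc1c(C=[O+]c2cc(=O)n(C)c3c(OC)c(OC)ccc23)c(=O)n(C)c2c(OC)c(OC)ccc12 | intermediate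
16 | dimethylallyl cation after closure of ring D, with cis hydrogens at the two new ring-D stereocentres (phosphate counter-ion) | CC(C)=C[CH+][C@H]1[C@@H](Oc2cc(=O)n(C)c3c(OC)c(OC)ccc23)c2c(c3ccc(OC)c(OC)c3n(C)c2=O)OC1(C)C | intermediate
17 | CNP0314650.1: cis-fused bis(pyranoquinolone), (S) at the CH bearing the 2-methylprop-1-enyl group, (S) at the ring-fusion CH next to CMe2, (R) at the ring-fusion O–CH | COc1ccc2c3c(c(=O)n(C)c2c1OC)[C@@H](C=C(C)C)[C@H]1[C@@H](O3)c2c(c3ccc(OC)c(OC)c3n(C)c2=O)OC1(C)C | target

**Summary**

Total step count: 8. Longest linear sequence: 7 steps (steps 1, 2, 3, 5, 6, 7, 8); step 4 is a one-step side branch.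

Steps most likely to fail:

Step 8 (Proposed new method). Several processes may go wrong. Hydride abstraction without the chiral acid would pair the cation with the achiral hydroquinone anion and erode the enantioselectivity. The acid may ionise the tertiary dienyl ether or the benzylic C–O bond before oxidation. The first closure may give some trans ring fusion. Further hydride loss at the doubly allylic CH may over-oxidise the product. The fallback uses known reaction types only, sets out from 6 and rejoins the route at 17. Condensation of 6 with 3-methylbut-2-enal (ethylenediammonium diacetate as catalyst, toluene, reflux; Knoevenagel condensation followed by oxa-6π electrocyclisation) should give the pyranoquinolone veprisine F1. Heating F1 (1,2-dichlorobenzene, about 180 °C) should open part of it to the ring-opened quinone methide F2. F2 should add as a 1-oxadiene across the pyran C=C bond of a second molecule of F1 (inverse-electron-demand hetero-Diels–Alder reaction) to give 17 together with its mirror image, the enantiomer of the target F3. Chromatography should remove other dimers, and preparative HPLC on a chiral stationary phase should separate 17 from F3.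

Step 5. The hindered tertiary alkoxide may substitute slowly, and the product ether may ionise or eliminate to a triene during the reaction. The fallback forms the same C–O bond from the other side, sets out from 8 and 10 and returns at 12. Hydrolysis of 8 (aq. NaOH, THF; then HCl) should give the hydroxy aldehyde F4. Alcohol 10 with trichloroacetonitrile and catalytic 1,8-diazabicyclo[5.4.0]undec-7-ene (CH2Cl2, −20 °C) should give the dienyl trichloroacetimidate F5, which is used at once. The acidic enol F4 protonates F5 and should be O-alkylated through the symmetrical pentadienyl cation, both tertiary ends of which lead to the same ether 12.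

Step 7. The activated alcohol may ionise and cyclise onto its own diene before the nucleophile arrives, or 6 may be alkylated at C-3 instead of O-4. The fallback inverts the polarity so that no cation can form, sets out from 6 and 13 and returns at 14. Compound 6 with POCl3 (90 °C) should give the 4-chloroquinolone F6. Alcohol 13 with NaH (THF/DMF, 0 °C) should give the sodium alkoxide of 13 F7, which should displace the chloride of F6 by addition–elimination at no more than 40 °C to give 14.

**Further compounds**

F1 | step 8 | veprisine (7,8-dimethoxy-2,2,6-trimethyl-2H-pyrano[3,2-c]quinolin-5(6H)-one) | COc1ccc2c3c(c(=O)n(C)c2c1OC)C=CC(C)(C)O3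
F2 | step 8 | 7,8-dimethoxy-1-methyl-3-(3-methylbut-2-en-1-ylidene)quinoline-2,4(1H,3H)-dione (ring-opened quinone methide) | COc1ccc2c(c1OC)N(C)C(=O)C(=CC=C(C)C)C2=O
F3 | step 8 | enantiomer of 17 | COc1ccc2c3c(c(=O)n(C)c2c1OC)[C@H](C=C(C)C)[C@@H]1[C@H](O3)c2c(c3ccc(OC)c(OC)c3n(C)c2=O)OC1(C)C
F4 | step 5 | 4-hydroxy-7,8-dimethoxy-1-methyl-2-oxo-1,2-dihydroquinoline-3-carbaldehyde | O=Cc1c(O)c2ccc(OC)c(OC)c2n(C)c1=O
F5 | step 5 | (3E)-2,6-dimethylhepta-3,5-dien-2-yl 2,2,2-trichloroacetimidate | CC(C)=C/C=C/C(C)(C)OC(=N)C(Cl)(Cl)Cl
F6 | step 7 | 4-chloro-7,8-dimethoxy-1-methylquinolin-2(1H)-one | COc1ccc2c(Cl)cc(=O)n(C)c2c1OC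
F7 | step 7 | sodium alkoxide of 13 | CC(C)=C/C=C/C(C)(C)Oc1c(C[O-])c(=O)n(C)c2c(OC)c(OC)ccc12.[Na+]
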